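## Structural features

The target is a cis-fused eremophilane (a 4,5-dimethyldecalin). Ring A (C1–C5, C10) carries the C2 ketone and the vicinal cis methyl groups C15 (on C4) and C14 (on quaternary C5). Ring B (C5–C10) carries a 7β-isopropenyl group, an 8α-tiglate and a 9α-angelate. Six contiguous stereocentres (C4, C5, C10, C9, C8, C7) run around the two rings: H10, C14, C15 and the isopropenyl group stand on one face and both acyloxy groups on the other. In the preferred chair–chair conformer the C9 oxygen is therefore axial and syn to C4 across ring B. The fragile groups are the Z-configured angelate (isomerises to the tiglate), the cis-diol diester (acyl migration while one hydroxyl is free), the isopropenyl group next to C8 (moves into conjugation if C8 is a ketone) and the doubly enolisable C2 ketone. The real difficulty is not the skeleton but the dense, regiochemically distinct functionality of ring B, all of which has to grow out of one carbonyl carbon (C8), with the C9 oxygen on the concave side. The key step exploits the fact that C1 and C3 both flank C2 and that C1 is bonded to C10: ring A can be closed from a three-carbon acetone-type unit (C1–C2–C3) onto a ring B enone whose quaternary C5 holds C4 as a formyl group, and C5 then dictates C10.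

## Logic of the disconnections

22 ⇒ 21. The two C2–O bonds of a dioxolane are added retrosynthetically. C2 has to stay silent while enolate and hydride chemistry is done at C8 and C9, and an acetal needs no redox correction at the end. Every intermediate behind 21 then has only one reactive carbonyl. The forward step must be a hydrolysis that spares a Z-enoate, a cis-diol diester and a 1,1-disubstituted alkene.

21 ⇒ 20. The C9–O acyl bond is cut so that the most fragile ester arrives last. The C8 ester already sits on the less hindered equatorial oxygen, so an acyl shift to O9 would be uphill. The forward step must acylate an axial, hindered alcohol without Z-to-E isomerisation.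

20 ⇒ 19 ⇒ 18. The C9–H bond is cut: the 9α-alcohol is traced to the C9 ketone and that to the epimeric alcohol. An electrophilic oxygen source cannot be expected to reach the concave α face of C9, whereas hydride from the convex face gives exactly the axial alcohol. The gain is that the C9 configuration of every compound from 10 to 18 becomes irrelevant. The forward reduction must choose the ketone over the enoate and must not let the neighbouring ester move.

18 ⇒ 17 ⇒ 16. The O–Si bond is restored, then the C11=C12 alkene is traced to a tertiary alcohol (C11–O and C12–H). An isopropenyl group next to a C8 ketone would slip into conjugation, so it is made only after C8 has become an ester carbinol. The forward elimination must go toward a methyl group and not toward C7.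

16 ⇒ 15 ⇒ 14. The C8–O acyl bond and then the C8–H bond are cut. The tiglate is both the final C8 ester and the protecting group for O8 during the C9 inversion, so no extra protection is spent. The forward reduction must deliver hydride axially from the β face and must not trigger a retro-aldol reaction.

14 ⇒ 13. The C7–C11 bond is cut (an aldol addition of a three-carbon ketone). This removes three carbons and the C7 stereocentre. The forward step needs enolisation toward C7 only, which the C9 substituent of 13 guarantees, and attack on the β face.

13 ⇒ 12. The C2 acetal is removed. The forward ketalisation must tell C2 from C8, and the 9-silyloxy group next to C8 provides that.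

12 ⇒ 11. A C3–carboxyl bond is put back. The ester is what the annulation leaves behind and what makes C2 distinguishable from C8 in the preceding steps. Its removal must be neutral so that the silyl ether survives.

11 ⇒ 9 ⇒ 8. The C9–O bond is cut by way of the C8=C9 enol ether. The cis-fused C8 ketone of 8 enolises toward the ring fusion, and the β-keto ester hides C2 as its own enol ether in the same operation. The forward steps need regioselective enolisation and an oxidant that chooses the electron-rich enol ether.

8 ⇒ 7. The C4–C15 bond is cut (conjugate addition of a methyl nucleophile). The alkene of 7 is doubly activated, so the addition can be run cold in the presence of the C8 ketone. It must deliver the methyl group to the β face.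

7 ⇒ 4 + 5. The key disconnection cuts C3–C4 and C1–C10 and opens ring A. It reduces a bicyclic, differentiated diketone to a monocyclic enone aldehyde and a commodity β-keto ester. The forward step must condense at the aldehyde before anything adds to the enone and must close the ring through carbon, with cis fusion.

4 ⇒ 1 + 2. C5–C10 and C6–C7 are cut (Diels–Alder reaction). This leaves two commercial building blocks. The forward step must be enantioselective at the quaternary carbon and must take place at the C=C bond, not the C=O bond, of the enal.

## Other disconnections considered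

Alternative 1: The cut is C4–C5, together with a C2–C7 bond that exists only in the precursor. Going forward, the potassium alkoxide of the bicyclo[2.2.2]octenol A1 would undergo an anionic oxy-Cope rearrangement: C4 of the (Z)-propenyl group bonds to C5 of the ring alkene while C2–C7 breaks, and the enolate left behind becomes the C2 ketone of the cis-fused enone A2.
- In its favour: one concerted step would set C4, C5 and C10 in the right relative sense, because the bicycle enforces a boat-like transition state and the Z geometry translates into the C4 methyl configuration. A2 already has C2 as a free ketone and C8 as an acetal. Its C6=C7 bond would leave C9 as the only enolisable position next to C8 once the acetal is removed.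
- Against it here: A1 stems from achiral cyclohexadienone cycloaddition chemistry, so the absolute configuration would need a resolution or an auxiliary. The C1 acetal is oxygen the target does not contain and would have to be removed reductively next to the C2 ketone. The ring B alkene would still have to be turned into the C7 isopropenyl / C8 ester pattern.
- Comparison: on structure the alternative is the better one in two respects, since the C4 methyl group arrives stereospecifically without a cuprate step and the C2/C8 and C7/C9 distinctions are built in. On step economy up to the bicyclic core it is the equal of the chosen plan. Mechanistically a sigmatropic shift is at least as dependable as a tether-controlled ionic closure. The chosen plan is better on absolute stereocontrol (one catalytic cycloaddition) and carries no surplus oxygen.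

Alternative 2: The cut is C5–C6, again with a temporary C2–C7 bond. Going forward, the extended silyl dienol ether A3 of ring A would add the enone A4 (methyl vinyl ketone) across C5 and C2 on the face opposite the C4 methyl group to give the endo adduct A5. Cleavage of the bridgehead silyl ether would then open C2–C7 by a retro-aldol reaction, and the freed methyl ketone (C8, C9) would close ring B by Michael addition to C10, ending at the cis-fused dione A6.
- In its favour: the quaternary centre C5 and the cis relationship of C14 and C15 would be set in a cycloaddition under control of the adjacent C4 stereocentre. The ortho regiochemistry of a 1-siloxy diene is dependable. All ring carbons come from two small units.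
- Against it here: forming A3 requires γ-deprotonation in competition with the cross-conjugated isomer. The enantiopure ring A enone must be made first. A6 has two saturated ketones (C2 and C8) and no handle to tell them apart, so the differentiation that the β-keto ester gives in the chosen plan would have to be found elsewhere.
- Comparison: for the C4/C5 pair the alternative is the equal or the better, because no facial question of a cuprate addition arises. The cis fusion has the same origin (a tether on C5) in both plans. Step economy is about equal up to the bicyclic diketone, and the chosen plan is ahead afterwards because 8 is already differentiated at C2.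

Alternative 3: The cut takes C1 out of ring A (C1–C2 and C1–C10) and leaves a cyclopentanone. Going forward, the silyl enol ether A7 (C2=C10) would be cyclopropanated with a zinc carbenoid, the shared C2–C10 bond of the siloxycyclopropane opened oxidatively, and elimination would give the ring A enone A8. Oxidation of the butenyl terminus to a methyl ketone and Michael closure onto C10 would then lead to A6.
- In its favour: C4 and C5 would be fixed at the five-membered-ring stage, where conjugate addition trans to an existing methyl group is dependable. The ring expansion places the enone exactly where ring B must close.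
- Against it here: the enol ether must form toward C10, the methylene next to the quaternary carbon, and not toward C3, and nothing secures this. The sequence is the most linear of the four, spends two to three steps on inserting one carbon, and ends at the same undifferentiated A6 as alternative 2.
- Comparison: for the C4/C5 pair it is the equal of alternative 2 and arguably better than the chosen plan. Each step is a known operation of fair reliability. On step economy and on the later ring B chemistry the chosen plan is better, since one flask builds ring A together with the C2 handle.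

Key step: step 2

Remark on numbering: eremophilane numbering is used throughout. Ring A is C1–C5 and C10, ring B is C5–C10, C14 is the methyl group on C5, C15 the methyl group on C4, and C11–C13 the three-carbon unit on C7. β is the face on which C14 stands, α the opposite face.

Remark on the structures: 4 (at C5) and 7 (at C5 and C10) were checked against the target, agree with it, and are used unchanged.

Remark on the way to 4: a chiral Lewis acid with a 1-methoxy-3-siloxy diene is expected to favour reaction at the C=O bond of the enal, so the more nucleophilic amino siloxy diene 2 and a chiral hydrogen-bond donor are used instead.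

Assumption: the (R,R)-configured diol catalyst is taken to give (S)-4; if the sense of induction is the opposite, its antipode is used.

## Route

Step 1
Reactants: 1 methacrolein; 2 (E)-3-(tert-butyldimethylsilyloxy)-N,N-dimethylbuta-1,3-dien-1-amine
Product: 4 (S)-1-methyl-4-oxocyclohex-2-ene-1-carbaldehyde, via cycloadduct 3 (not isolated)
Conditions: (4R,5R)-2,2-dimethyl-α,α,α′,α′-tetra(1-naphthyl)-1,3-dioxolane-4,5-dimethanol (20 mol%), toluene, −80 °C; then aq. HF, MeCN, −20 → 0 °C
Reagents that add atoms: none
Why: Hydrogen-bond-catalysed Diels–Alder reaction: the diol activates the formyl group of 1 and shields one face of the enal, and the amino siloxy diene adds to the C=C bond with its amino-bearing terminus next to the quaternary carbon (C5–C10 and C6–C7 formed), which sets C5. Acid then hydrolyses the silyl enol ether of 3 and eliminates dimethylamine to give the enone; C5 is quaternary and cannot epimerise.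

Step 2
Reactants: 4 (S)-1-methyl-4-oxocyclohex-2-ene-1-carbaldehyde; 5 tert-butyl 3-oxobutanoate
Product: 7 tert-butyl (4aS,8aS)-8a-methyl-3,6-dioxo-3,4,4a,5,6,7,8,8a-octahydronaphthalene-2-carboxylate, via Knoevenagel adduct 6 (not isolated)
Conditions: piperidine (0.2 equiv), AcOH (0.2 equiv), 4 Å molecular sieves, CH2Cl2, 0 °C → rt; then DBU (0.3 equiv), rt
Reagents that add atoms: none
Why: Piperidinium acetate turns the non-enolisable aldehyde of 4 into an iminium ion, the enol of 5 attacks it through its methylene carbon, and loss of the amine gives the alkylidene acetoacetate 6 (C3=C4), a Knoevenagel condensation; the aldehyde is far more electrophilic than the hindered C10, so this bond forms first. The two geometrical isomers of 6 interconvert by reversible conjugate addition of the amine, so the isomer whose acetyl group faces ring B is always available. DBU then deprotonates the acetyl methyl group (C1), and the cross-conjugated dienolate adds to C10, the β carbon of the ring B enone, in a 6-exo-trig intramolecular Michael addition that closes ring A (C1–C10). The closest known reaction type is the Knoevenagel–Michael formal [3+3] cyclohexenone annulation of β-keto esters. The new stereocentre C10 is controlled by quaternary C5: the short tether can reach C10 only on the face of ring B that carries the C4 arm, by axial attack on the half-chair enone, so the fusion is cis with H10 and C14 on the same face. Attack through the dienolate oxygen at C10 is reversible whereas the carbon–carbon bond is not, so the carbocycle accumulates, and the product cannot deconjugate because C5 is quaternary. The selectivities needed are condensation before conjugate addition and C- over O-cyclisation; the first rests on the higher electrophilicity of the aldehyde, the second on the reversibility of the hetero-Michael pathway.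

Step 3
Reactants: 7 tert-butyl (4aS,8aS)-8a-methyl-3,6-dioxo-3,4,4a,5,6,7,8,8a-octahydronaphthalene-2-carboxylate
Product: 8 tert-butyl 4β,5β-dimethyl-2,8-dioxo-10βH-cis-decalin-3-carboxylate
Conditions: Me2CuLi (from CuI and MeLi, 1.3 equiv), Et2O, −78 °C; aq. NH4Cl
Reagents that add atoms: lithium dimethylcuprate, [Li+].C[Cu-]C
Why: Conjugate addition of a lithium dialkylcuprate to a doubly activated alkylidene β-keto ester is fast at −78 °C and leaves the saturated C8 ketone alone. The α face of ring A is covered by ring B (C9 is axial on that side), so the methyl group should enter C4 on the exposed β face, cis to C14; C3 is enolisable and of no consequence.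

Step 4
Reactants: 8 tert-butyl 4β,5β-dimethyl-2,8-dioxo-10βH-cis-decalin-3-carboxylate
Product: 9 tert-butyl 2,8-bis(tert-butyldimethylsilyloxy)-4β,5β-dimethyl-10βH-cis-decala-2,8-diene-3-carboxylate
Conditions: TBSOTf (2.5 equiv), Et3N (4 equiv), CH2Cl2, 0 °C → rt
Reagents that add atoms: tert-butyldimethylsilyl trifluoromethanesulfonate, CC(C)(C)[Si](C)(C)OS(=O)(=O)C(F)(F)F
Why: Soft enolisation with a silyl triflate and an amine gives the thermodynamic enol ethers: the β-keto ester is silylated on the C2 oxygen (C2=C3), and the C8 ketone of the cis-fused ring enolises toward the ring-fusion side (C8=C9), as cis-fused 2-decalones with an angular methyl group do. The C2 enol ether also hides the ring A carbonyl during the next step.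

Step 5
Reactants: 9 tert-butyl 2,8-bis(tert-butyldimethylsilyloxy)-4β,5β-dimethyl-10βH-cis-decala-2,8-diene-3-carboxylate
Product: 11 tert-butyl 9β-(tert-butyldimethylsilyloxy)-4β,5β-dimethyl-2,8-dioxo-10βH-cis-decalin-3-carboxylate, via silyloxy ketone 10 (not isolated)
Conditions: mCPBA (1.1 equiv), NaHCO3, CH2Cl2, −20 °C; then dilute aq. HCl, THF, 0 °C
Reagents that add atoms: 3-chloroperoxybenzoic acid, OOC(=O)c1cccc(Cl)c1
Why: Rubottom oxidation: the peracid epoxidises the electron-rich C8=C9 enol ether on the open β face, the silyl group shifts to the new oxygen and the C8 ketone returns with a 9-silyloxy group, while the C2=C3 enol ether is deactivated by its conjugated ester and survives until dilute acid hydrolyses it to the β-keto ester. The configuration at C9 is reset in steps 13 and 14, so the facial outcome here does not matter.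

Step 6
Reactants: 11 tert-butyl 9β-(tert-butyldimethylsilyloxy)-4β,5β-dimethyl-2,8-dioxo-10βH-cis-decalin-3-carboxylate
Product: 12 9β-(tert-butyldimethylsilyloxy)-4β,5β-dimethyl-10βH-cis-decalin-2,8-dione
Conditions: DMSO, H2O (2 equiv), 130 °C
Reagents that add atoms: none
Why: Thermal cleavage of the tert-butyl β-keto ester (loss of 2-methylpropene, then decarboxylation of the β-keto acid through a six-membered transition state) under neutral conditions spares the silyl ether. C4 is not enolisable and keeps its configuration.

Step 7
Reactants: 12 9β-(tert-butyldimethylsilyloxy)-4β,5β-dimethyl-10βH-cis-decalin-2,8-dione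
Product: 13 9β-(tert-butyldimethylsilyloxy)-2,2-(ethylenedioxy)-4β,5β-dimethyl-10βH-cis-decalin-8-one
Conditions: ethane-1,2-diol (5 equiv), pyridinium p-toluenesulfonate (0.1 equiv), benzene, reflux, azeotropic removal of water
Reagents that add atoms: ethane-1,2-diol, OCCO
Why: Acid-catalysed ketalisation: the C8 carbonyl is flanked by the bulky 9-silyloxy group and inductively deactivated by it, so only the unhindered C2 ketone should form the dioxolane. Enolisation at C9 under these conditions would be harmless because C9 is reset later.

Step 8
Reactants: 13 9β-(tert-butyldimethylsilyloxy)-2,2-(ethylenedioxy)-4β,5β-dimethyl-10βH-cis-decalin-8-one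
Product: 14 9β-(tert-butyldimethylsilyloxy)-2,2-(ethylenedioxy)-7β-(2-hydroxypropan-2-yl)-4β,5β-dimethyl-10βH-cis-decalin-8-one
Conditions: LiN(i-Pr)2 (1.1 equiv), THF, −78 °C; acetone (3 equiv), −78 °C; AcOH quench at −78 °C
Reagents that add atoms: acetone, CC(C)=O
Why: Kinetic deprotonation at the only α-methylene left (C7; C9 is a hindered methine bearing the silyloxy group) followed by aldol addition to acetone. The α face of C7 is blocked by C4, which is syn-axial across ring B, so the electrophile should approach on the β face, and the 7β (equatorial) adduct is also the more stable one.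

Step 9
Reactants: 14 9β-(tert-butyldimethylsilyloxy)-2,2-(ethylenedioxy)-7β-(2-hydroxypropan-2-yl)-4β,5β-dimethyl-10βH-cis-decalin-8-one
Product: 15 9β-(tert-butyldimethylsilyloxy)-2,2-(ethylenedioxy)-7β-(2-hydroxypropan-2-yl)-4β,5β-dimethyl-10βH-cis-decalin-8α-ol
Conditions: NaBH4, CeCl3·7H2O, MeOH, −78 → −40 °C
Reagents that add atoms: none
Why: Luche-type borohydride reduction at low temperature avoids retro-aldol cleavage of the β-hydroxy ketone. The small hydride should attack C8 axially from the β face, between two equatorial neighbours, and give the equatorial 8α-alcohol, trans to the C7 side chain.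

Step 10
Reactants: 15 9β-(tert-butyldimethylsilyloxy)-2,2-(ethylenedioxy)-7β-(2-hydroxypropan-2-yl)-4β,5β-dimethyl-10βH-cis-decalin-8α-ol
Product: 16 9β-(tert-butyldimethylsilyloxy)-2,2-(ethylenedioxy)-7β-(2-hydroxypropan-2-yl)-4β,5β-dimethyl-10βH-cis-decalin-8α-yl (E)-2-methylbut-2-enoate
Conditions: (E)-2-methylbut-2-enoyl chloride (1.5 equiv), DMAP (0.2 equiv), pyridine, CH2Cl2, 0 °C → rt
Reagents that add atoms: (E)-2-methylbut-2-enoyl chloride (tigloyl chloride), C/C=C(\C)C(Cl)=O
Why: Acylation of the secondary alcohol with an acid chloride under nucleophilic catalysis; the tertiary alcohol does not react. The tiglate is the final C8 ester and also protects O8 during the inversion at C9.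

Step 11
Reactants: 16 9β-(tert-butyldimethylsilyloxy)-2,2-(ethylenedioxy)-7β-(2-hydroxypropan-2-yl)-4β,5β-dimethyl-10βH-cis-decalin-8α-yl (E)-2-methylbut-2-enoate
Product: 17 9β-(tert-butyldimethylsilyloxy)-2,2-(ethylenedioxy)-7β-isopropenyl-4β,5β-dimethyl-10βH-cis-decalin-8α-yl (E)-2-methylbut-2-enoate
Conditions: SOCl2 (1.5 equiv), pyridine, CH2Cl2, −20 → 0 °C
Reagents that add atoms: none
Why: Dehydration through the chlorosulfite with pyridine as base (an elimination of E2 type): the six methyl hydrogens are far more accessible than the single ring hydrogen at C7, and an isopropylidene group would suffer allylic 1,3-strain with the equatorial C8 ester, so the 1,1-disubstituted alkene should dominate. C8 is no longer a ketone, so the new alkene cannot move into conjugation.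

Step 12
Reactants: 17 9β-(tert-butyldimethylsilyloxy)-2,2-(ethylenedioxy)-7β-isopropenyl-4β,5β-dimethyl-10βH-cis-decalin-8α-yl (E)-2-methylbut-2-enoate
Product: 18 2,2-(ethylenedioxy)-9β-hydroxy-7β-isopropenyl-4β,5β-dimethyl-10βH-cis-decalin-8α-yl (E)-2-methylbut-2-enoate
Conditions: HF·pyridine, pyridine, THF, 0 °C → rt
Reagents that add atoms: none
Why: Fluoride cleavage of the silyl ether under weakly acidic, pyridine-buffered conditions, which should keep the adjacent tiglate from migrating and leave the dioxolane and both alkenes untouched.

Step 13
Reactants: 18 2,2-(ethylenedioxy)-9β-hydroxy-7β-isopropenyl-4β,5β-dimethyl-10βH-cis-decalin-8α-yl (E)-2-methylbut-2-enoate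
Product: 19 2,2-(ethylenedioxy)-7β-isopropenyl-4β,5β-dimethyl-9-oxo-10βH-cis-decalin-8α-yl (E)-2-methylbut-2-enoate
Conditions: DMP (1,1,1-triacetoxy-1,1-dihydro-1,2-benziodoxol-3(1H)-one, 1.5 equiv), NaHCO3, CH2Cl2, rt
Reagents that add atoms: none
Why: Dess–Martin oxidation of the secondary alcohol under buffered, non-basic conditions should give the C9 ketone without epimerising C10 or C8.

Step 14
Reactants: 19 2,2-(ethylenedioxy)-7β-isopropenyl-4β,5β-dimethyl-9-oxo-10βH-cis-decalin-8α-yl (E)-2-methylbut-2-enoate
Product: 20 2,2-(ethylenedioxy)-9α-hydroxy-7β-isopropenyl-4β,5β-dimethyl-10βH-cis-decalin-8α-yl (E)-2-methylbut-2-enoate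
Conditions: LiBH(s-Bu)3 (1.1 equiv), THF, −78 °C; AcOH quench at −78 °C
Reagents that add atoms: none
Why: Ketone reduction by a bulky trialkylborohydride: the α face of C9 is shielded by C4, which is syn-axial across ring B, so hydride should be delivered equatorially from the β face and give the axial 9α-alcohol, while the α,β-disubstituted enoate is not reduced at −78 °C. The cold acidic quench limits acyl transfer, which is in any case uphill from the equatorial O8 to the hindered axial O9.

Step 15
Reactants: 20 2,2-(ethylenedioxy)-9α-hydroxy-7β-isopropenyl-4β,5β-dimethyl-10βH-cis-decalin-8α-yl (E)-2-methylbut-2-enoate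
Product: 21 2,2-(ethylenedioxy)-7β-isopropenyl-4β,5β-dimethyl-8α-[(E)-2-methylbut-2-enoyloxy]-10βH-cis-decalin-9α-yl (Z)-2-methylbut-2-enoate
Conditions: (Z)-2-methylbut-2-enoic acid (3 equiv), 2,4,6-trichlorobenzoyl chloride (3 equiv), Et3N, toluene, rt; then 20, 80 °C
Reagents that add atoms: (Z)-2-methylbut-2-enoic acid (angelic acid), C/C=C(/C)C(=O)O
Why: Yamaguchi-type esterification with the preformed mixed anhydride of angelic acid, run without a nucleophilic catalyst, is the established way to acylate hindered alcohols without Z-to-E isomerisation of the angelate.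

Step 16
Reactants: 21 2,2-(ethylenedioxy)-7β-isopropenyl-4β,5β-dimethyl-8α-[(E)-2-methylbut-2-enoyloxy]-10βH-cis-decalin-9α-yl (Z)-2-methylbut-2-enoate
Product: 22 (4S,5R,7R,8R,9S,10S)-7-isopropenyl-4,5-dimethyl-8-[(E)-2-methylbut-2-enoyloxy]-2-oxo-cis-decalin-9-yl (Z)-2-methylbut-2-enoate
Conditions: pyridinium p-toluenesulfonate (0.3 equiv), acetone/H2O 10:1, 50 °C
Reagents that add atoms: water, O
Why: Acid-catalysed hydrolysis of the dioxolane under weakly acidic conditions that the two enoates and the isopropenyl group should tolerate. The 1,3-diaxial strain between the acetal and C9 makes this acetal labile.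

## Compound list

1 | methacrolein (2-methylprop-2-enal) | CC(=C)C=O | starting material
2 | (E)-3-(tert-butyldimethylsilyloxy)-N,N-dimethylbuta-1,3-dien-1-amine | CN(C)/C=C/C(=C)O[Si](C)(C)C(C)(C)C | starting material
3 | (1S,2R)-2-(dimethylamino)-4-(tert-butyldimethylsilyloxy)-1-methylcyclohex-3-ene-1-carbaldehyde (endo cycloadduct, formyl cis to the amino group) | C1C[C@@](C=O)(C)[C@H](N(C)C)C=C1O[Si](C)(C)C(C)(C)C | intermediate
4 | (S)-1-methyl-4-oxocyclohex-2-ene-1-carbaldehyde | C1C[C@@](C=O)(C)C=CC1=O | intermediate
5 | tert-butyl 3-oxobutanoate | CC(=O)CC(=O)OC(C)(C)C | starting material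
6 | tert-butyl 2-acetyl-3-[(1S)-1-methyl-4-oxocyclohex-2-en-1-yl]prop-2-enoate (E/Z mixture) | C1C[C@@](C=C(C(C)=O)C(=O)OC(C)(C)C)(C)C=CC1=O | intermediate
7 | tert-butyl (4aS,8aS)-8a-methyl-3,6-dioxo-3,4,4a,5,6,7,8,8a-octahydronaphthalene-2-carboxylate (cis-fused 3-ene-2,8-dione, ester on C3, 10βH) | C1C[C@@]2(C)[C@H](CC(=O)C(C(=O)OC(C)(C)C)=C2)CC1=O | intermediate
8 | tert-butyl 4β,5β-dimethyl-2,8-dioxo-10βH-cis-decalin-3-carboxylate (keto form drawn with the ester 3α; largely enolised, C3 labile) | C1C[C@@]2(C)[C@H](CC(=O)[C@@H](C(=O)OC(C)(C)C)[C@@H]2C)CC1=O | intermediate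
9 | tert-butyl 2,8-bis(tert-butyldimethylsilyloxy)-4β,5β-dimethyl-10βH-cis-decala-2,8-diene-3-carboxylate | C1C[C@@]2(C)[C@H](CC(O[Si](C)(C)C(C)(C)C)=C(C(=O)OC(C)(C)C)[C@@H]2C)C=C1O[Si](C)(C)C(C)(C)C | intermediate
10 | tert-butyl 2,9β-bis(tert-butyldimethylsilyloxy)-4β,5β-dimethyl-8-oxo-10βH-cis-decal-2-ene-3-carboxylate | C1C[C@@]2(C)[C@H](CC(O[Si](C)(C)C(C)(C)C)=C(C(=O)OC(C)(C)C)[C@@H]2C)[C@@H](O[Si](C)(C)C(C)(C)C)C1=O | intermediate
11 | tert-butyl 9β-(tert-butyldimethylsilyloxy)-4β,5β-dimethyl-2,8-dioxo-10βH-cis-decalin-3-carboxylate (keto form drawn with the ester 3α; C3 labile) | C1C[C@@]2(C)[C@H](CC(=O)[C@@H](C(=O)OC(C)(C)C)[C@@H]2C)[C@@H](O[Si](C)(C)C(C)(C)C)C1=O | intermediate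
12 | 9β-(tert-butyldimethylsilyloxy)-4β,5β-dimethyl-10βH-cis-decalin-2,8-dione | C1C[C@@]2(C)[C@H](CC(=O)C[C@@H]2C)[C@@H](O[Si](C)(C)C(C)(C)C)C1=O | intermediate
13 | 9β-(tert-butyldimethylsilyloxy)-2,2-(ethylenedioxy)-4β,5β-dimethyl-10βH-cis-decalin-8-one | C1C[C@@]2(C)[C@H](CC3(OCCO3)C[C@@H]2C)[C@@H](O[Si](C)(C)C(C)(C)C)C1=O | intermediate
14 | 9β-(tert-butyldimethylsilyloxy)-2,2-(ethylenedioxy)-7β-(2-hydroxypropan-2-yl)-4β,5β-dimethyl-10βH-cis-decalin-8-one | CC(C)(O)[C@H]1C[C@@]2(C)[C@H](CC3(OCCO3)C[C@@H]2C)[C@@H](O[Si](C)(C)C(C)(C)C)C1=O | intermediate
15 | 9β-(tert-butyldimethylsilyloxy)-2,2-(ethylenedioxy)-7β-(2-hydroxypropan-2-yl)-4β,5β-dimethyl-10βH-cis-decalin-8α-ol | CC(C)(O)[C@H]1C[C@@]2(C)[C@H](CC3(OCCO3)C[C@@H]2C)[C@@H](O[Si](C)(C)C(C)(C)C)[C@@H]1O | intermediate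
16 | 9β-(tert-butyldimethylsilyloxy)-2,2-(ethylenedioxy)-7β-(2-hydroxypropan-2-yl)-4β,5β-dimethyl-10βH-cis-decalin-8α-yl (E)-2-methylbut-2-enoate | CC(C)(O)[C@H]1C[C@@]2(C)[C@H](CC3(OCCO3)C[C@@H]2C)[C@@H](O[Si](C)(C)C(C)(C)C)[C@@H]1OC(=O)/C(C)=C/C | intermediate
17 | 9β-(tert-butyldimethylsilyloxy)-2,2-(ethylenedioxy)-7β-isopropenyl-4β,5β-dimethyl-10βH-cis-decalin-8α-yl (E)-2-methylbut-2-enoate | C=C(C)[C@H]1C[C@@]2(C)[C@H](CC3(OCCO3)C[C@@H]2C)[C@@H](O[Si](C)(C)C(C)(C)C)[C@@H]1OC(=O)/C(C)=C/C | intermediate
18 | 2,2-(ethylenedioxy)-9β-hydroxy-7β-isopropenyl-4β,5β-dimethyl-10βH-cis-decalin-8α-yl (E)-2-methylbut-2-enoate | C=C(C)[C@H]1C[C@@]2(C)[C@H](CC3(OCCO3)C[C@@H]2C)[C@@H](O)[C@@H]1OC(=O)/C(C)=C/C | intermediate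
19 | 2,2-(ethylenedioxy)-7β-isopropenyl-4β,5β-dimethyl-9-oxo-10βH-cis-decalin-8α-yl (E)-2-methylbut-2-enoate | C=C(C)[C@H]1C[C@@]2(C)[C@H](CC3(OCCO3)C[C@@H]2C)C(=O)[C@@H]1OC(=O)/C(C)=C/C | intermediate
20 | 2,2-(ethylenedioxy)-9α-hydroxy-7β-isopropenyl-4β,5β-dimethyl-10βH-cis-decalin-8α-yl (E)-2-methylbut-2-enoate | C=C(C)[C@H]1C[C@@]2(C)[C@H](CC3(OCCO3)C[C@@H]2C)[C@H](O)[C@@H]1OC(=O)/C(C)=C/C | intermediate
21 | 2,2-(ethylenedioxy)-7β-isopropenyl-4β,5β-dimethyl-8α-[(E)-2-methylbut-2-enoyloxy]-10βH-cis-decalin-9α-yl (Z)-2-methylbut-2-enoate | C=C(C)[C@H]1C[C@@]2(C)[C@H](CC3(OCCO3)C[C@@H]2C)[C@H](OC(=O)/C(C)=C\C)[C@@H]1OC(=O)/C(C)=C/C | intermediate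
22 | (4S,5R,7R,8R,9S,10S)-7-isopropenyl-4,5-dimethyl-8-[(E)-2-methylbut-2-enoyloxy]-2-oxo-cis-decalin-9-yl (Z)-2-methylbut-2-enoate (9α-angeloyloxy-8α-tigloyloxy-10βH-eremophil-11-en-2-one) | C=C(C)[C@H]1C[C@@]2(C)[C@H](CC(=O)C[C@@H]2C)[C@H](OC(=O)/C(C)=C\C)[C@@H]1OC(=O)/C(C)=C/C | target

## Step count and least certain steps

Total: 16 steps. Longest linear sequence: 16 steps (from 1 and 2 to 22; 5 enters at step 2).

Step 2 (key step). What is most likely to go wrong is that intermolecular conjugate addition of the acetoacetate methylene carbon to C10, or addition of a second molecule of 5 to 6, outruns the slow deprotonation of the acetyl methyl group that ring closure needs. The fallback changes the three-carbon unit to one that is acidic at both ends. Starting from 4, condensation with di-tert-butyl 3-oxopentanedioate under the same amine catalysis gives an alkylidene derivative whose second methylene carbon is a β-keto ester carbanion; it adds to C10 without strong base and closes ring A to di-tert-butyl 5-methyl-2,8-dioxo-10βH-cis-decal-3-ene-1,3-dicarboxylate F1. The same two bonds and the same cis fusion result. F1 is then taken through the operations of steps 3 to 6 with the extra ester as a passenger: cuprate addition gives di-tert-butyl 4β,5β-dimethyl-2,8-dioxo-10βH-cis-decalin-1,3-dicarboxylate F2, double silylation gives the bis(silyl enol ether) di-tert-butyl 2,8-bis(tert-butyldimethylsilyloxy)-4β,5β-dimethyl-10βH-cis-decala-2,8-diene-1,3-dicarboxylate F3, Rubottom oxidation with acid work-up gives di-tert-butyl 9β-(tert-butyldimethylsilyloxy)-4β,5β-dimethyl-2,8-dioxo-10βH-cis-decalin-1,3-dicarboxylate F4, and heating in wet DMSO removes both ester groups and returns to the route at 12.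

Step 3. The risk is poor facial selectivity, that is, delivery of the methyl group to the α face of ring A. The fallback changes the stereo-determining event from carbon delivery to hydrogen delivery, which gives the opposite C4 configuration from the same accessible face. Starting from 7, cuprate addition with trapping of the enolate by PhSeBr gives tert-butyl 4,5-dimethyl-2,8-dioxo-3-(phenylselanyl)-cis-decalin-3-carboxylate F5 (C3/C4 mixture). Oxidation with H2O2 and syn-elimination of the selenoxide gives the tetrasubstituted alkene tert-butyl 4,5-dimethyl-2,8-dioxo-10βH-cis-decal-3-ene-3-carboxylate F6. Hydrogenation (H2, Pd/C, EtOAc) then adds hydrogen to C4 from the accessible face and comes back to the route at 8.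

Step 4. The risk is loss of regiocontrol in the enolisation of the C8 ketone (toward C7 instead of C9), or silylation that stops at the β-keto ester. The fallback takes the C8=C9 enol ether directly from the Michael event, where its position is fixed by mechanism. It sets out from 6, isolated for this purpose after the condensation stage of step 2. TBSOTf and Et3N convert the acetyl group into its silyl dienol ether, which closes onto the silyl-activated enone in an intramolecular Mukaiyama–Michael reaction and leaves the ring B oxygen silylated: tert-butyl 8-(tert-butyldimethylsilyloxy)-5-methyl-2-oxo-10βH-cis-decala-3,8-diene-3-carboxylate F7. Cuprate addition to F7 and silylation of the resulting β-keto ester enolate with TBSOTf in the same flask come back to the route at 9.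

Step 11. The risk is elimination toward C7 (the isopropylidene isomer) or ionisation with participation of the neighbouring ester. The fallback is a Peterson olefination, in which a silicon substituent fixes the position of the double bond. It sets out from 13. The C7 lithium enolate (with CeCl3 to suppress proton transfer) adds to 1-(trimethylsilyl)propan-2-one to give the β-hydroxysilane 9β-(tert-butyldimethylsilyloxy)-2,2-(ethylenedioxy)-7β-[2-hydroxy-1-(trimethylsilyl)propan-2-yl]-4β,5β-dimethyl-10βH-cis-decalin-8-one F8. Reduction as in step 9 gives the 8α-alcohol F9, and acylation as in step 10 gives the 8α-tiglate F10. BF3·OEt2 (CH2Cl2, −40 °C) then induces the elimination of the silyl and hydroxyl groups and comes back to the route at 17.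

Step 14. Facial selectivity is expected to be good, but conjugate reduction of the tiglate or transfer of the tigloyl group to the new cis hydroxyl would each erode the result. The fallback inverts C9 by substitution instead of by oxidation and reduction: a Mitsunobu reaction of 18 with angelic acid (PPh3, diisopropyl azodicarboxylate, toluene) would replace the equatorial 9β-hydroxyl by the angelate with inversion. It sets out from 18 and comes back at 21, leaving out 19 and 20 (no new compound, F0). The displacement has to enter on the hindered α face, which is why it is only the reserve.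

Step 15. The risk is slow acylation of the axial alcohol, with Z-to-E isomerisation of the acyl donor or ester scrambling between O8 and O9 at the temperature needed. The fallback builds the Z-alkene after the acylation. It sets out from 20, which is esterified with 2-[bis(2,2,2-trifluoroethoxy)phosphoryl]propanoic acid (a water-soluble carbodiimide, DMAP) to the phosphonate 2,2-(ethylenedioxy)-7β-isopropenyl-4β,5β-dimethyl-8α-[(E)-2-methylbut-2-enoyloxy]-10βH-cis-decalin-9α-yl 2-[bis(2,2,2-trifluoroethoxy)phosphoryl]propanoate F11. Still–Gennari olefination with acetaldehyde (KN(SiMe3)2, 18-crown-6, THF, −78 °C) then gives the Z-configured 2-methylbut-2-enoate and comes back to the route at 21.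

## Further compounds

F1 | step 2 | di-tert-butyl 5-methyl-2,8-dioxo-10βH-cis-decal-3-ene-1,3-dicarboxylate (C1 enolisable, unspecified) | C1C[C@@]2(C)[C@H](C(C(=O)OC(C)(C)C)C(=O)C(C(=O)OC(C)(C)C)=C2)CC1=O
F2 | step 2 | di-tert-butyl 4β,5β-dimethyl-2,8-dioxo-10βH-cis-decalin-1,3-dicarboxylate (C1 and C3 enolisable, unspecified) | C1C[C@@]2(C)[C@H](C(C(=O)OC(C)(C)C)C(=O)C(C(=O)OC(C)(C)C)[C@@H]2C)CC1=O
F3 | step 2 | di-tert-butyl 2,8-bis(tert-butyldimethylsilyloxy)-4β,5β-dimethyl-10βH-cis-decala-2,8-diene-1,3-dicarboxylate | C1C[C@@]2(C)[C@H](C(C(=O)OC(C)(C)C)C(O[Si](C)(C)C(C)(C)C)=C(C(=O)OC(C)(C)C)[C@@H]2C)C=C1O[Si](C)(C)C(C)(C)C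
F4 | step 2 | di-tert-butyl 9β-(tert-butyldimethylsilyloxy)-4β,5β-dimethyl-2,8-dioxo-10βH-cis-decalin-1,3-dicarboxylate | C1C[C@@]2(C)[C@H](C(C(=O)OC(C)(C)C)C(=O)C(C(=O)OC(C)(C)C)[C@@H]2C)[C@@H](O[Si](C)(C)C(C)(C)C)C1=O
F5 | step 3 | tert-butyl 4,5-dimethyl-2,8-dioxo-3-(phenylselanyl)-10βH-cis-decalin-3-carboxylate (C3 and C4 unspecified) | C1C[C@@]2(C)[C@H](CC(=O)C([Se]c3ccccc3)(C(=O)OC(C)(C)C)C2C)CC1=O
F6 | step 3 | tert-butyl 4,5-dimethyl-2,8-dioxo-10βH-cis-decal-3-ene-3-carboxylate | C1C[C@@]2(C)[C@H](CC(=O)C(C(=O)OC(C)(C)C)=C2C)CC1=O
F7 | step 4 | tert-butyl 8-(tert-butyldimethylsilyloxy)-5-methyl-2-oxo-10βH-cis-decala-3,8-diene-3-carboxylate | C1C[C@@]2(C)[C@H](CC(=O)C(C(=O)OC(C)(C)C)=C2)C=C1O[Si](C)(C)C(C)(C)C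
F8 | step 11 | 9β-(tert-butyldimethylsilyloxy)-2,2-(ethylenedioxy)-7β-[2-hydroxy-1-(trimethylsilyl)propan-2-yl]-4β,5β-dimethyl-10βH-cis-decalin-8-one (carbinol carbon unspecified) | C[Si](C)(C)CC(C)(O)[C@H]1C[C@@]2(C)[C@H](CC3(OCCO3)C[C@@H]2C)[C@@H](O[Si](C)(C)C(C)(C)C)C1=O
F9 | step 11 | 9β-(tert-butyldimethylsilyloxy)-2,2-(ethylenedioxy)-7β-[2-hydroxy-1-(trimethylsilyl)propan-2-yl]-4β,5β-dimethyl-10βH-cis-decalin-8α-ol | C[Si](C)(C)CC(C)(O)[C@H]1C[C@@]2(C)[C@H](CC3(OCCO3)C[C@@H]2C)[C@@H](O[Si](C)(C)C(C)(C)C)[C@@H]1O
F10 | step 11 | 9β-(tert-butyldimethylsilyloxy)-2,2-(ethylenedioxy)-7β-[2-hydroxy-1-(trimethylsilyl)propan-2-yl]-4β,5β-dimethyl-10βH-cis-decalin-8α-yl (E)-2-methylbut-2-enoate | C[Si](C)(C)CC(C)(O)[C@H]1C[C@@]2(C)[C@H](CC3(OCCO3)C[C@@H]2C)[C@@H](O[Si](C)(C)C(C)(C)C)[C@@H]1OC(=O)/C(C)=C/C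
F0 | step 14 | none | none
F11 | step 15 | 2,2-(ethylenedioxy)-7β-isopropenyl-4β,5β-dimethyl-8α-[(E)-2-methylbut-2-enoyloxy]-10βH-cis-decalin-9α-yl 2-[bis(2,2,2-trifluoroethoxy)phosphoryl]propanoate (phosphonate α-carbon unspecified) | C=C(C)[C@H]1C[C@@]2(C)[C@H](CC3(OCCO3)C[C@@H]2C)[C@H](OC(=O)C(C)P(=O)(OCC(F)(F)F)OCC(F)(F)F)[C@@H]1OC(=O)/C(C)=C/C
A1 | alternative 1 | 7,7-diethoxy-3,3-dimethoxy-5-methyl-2-[(Z)-prop-1-en-1-yl]bicyclo[2.2.2]oct-5-en-2-ol (propenyl group syn to the C5=C6 bridge) | C/C=C\[C@@]1(O)C(OC)(OC)[C@@H]2CC(OCC)(OCC)[C@H]1C=C2C
A2 | alternative 1 | cis-fused 8,8-diethoxy-1,1-dimethoxy-4β,5β-dimethyl-10βH-decal-6-en-2-one | C1=C[C@@]2(C)[C@H](C(OC)(OC)C(=O)C[C@@H]2C)CC1(OCC)OCC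
A3 | alternative 2 | tert-butyl{[(5S)-4,5-dimethylcyclohexa-1,3-dien-1-yl]oxy}dimethylsilane | C[C@H]1CC(O[Si](C)(C)C(C)(C)C)=CC=C1C
A4 | alternative 2 | but-3-en-2-one (methyl vinyl ketone) | CC(=O)C=C
A5 | alternative 2 | 1-[1-(tert-butyldimethylsilyloxy)-4,8-dimethylbicyclo[2.2.2]oct-5-en-2-yl]ethanone (endo acetyl) | CC(=O)[C@H]1C[C@@]2(C)C=C[C@]1(O[Si](C)(C)C(C)(C)C)C[C@@H]2C
A6 | alternative 2 | 4β,5β-dimethyl-10βH-cis-decalin-2,8-dione | C1C[C@@]2(C)[C@H](CC(=O)C[C@@H]2C)CC1=O
A7 | alternative 3 | {[3-(but-3-en-1-yl)-3,4-dimethylcyclopent-1-en-1-yl]oxy}trimethylsilane (both stereocentres as in the target) | C=CCC[C@@]1(C)C=C(O[Si](C)(C)C)C[C@@H]1C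
A8 | alternative 3 | 4-(but-3-en-1-yl)-4,5-dimethylcyclohex-2-en-1-one (both stereocentres as in the target) | C=CCC[C@@]1(C)C=CC(=O)C[C@@H]1C
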